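**Retrosynthetic overview**
1. The target is methyl 3β-angeloyloxy-4β-hydroxyeudesma-5,11(13)-dien-12-oate; the angelate is put on last by acylating the secondary 3-OH of cis-diol 19.
2. Diol 19 comes from the cis-epoxy alcohol 18 by titanium-mediated epoxide-to-allylic-alcohol isomerization; 18 comes from enone ester 16 by 1,2-reduction and hydroxyl-directed epoxidation.
3. The methyl acrylate side chain comes from the isopropenyl group of (+)-α-cyperone 11 (allylic oxidation, oxidation to the acid, methylation).
4. α-Cyperone comes from 1,5-diketone 9 by aldol condensation; 9 comes from the intermolecular Michael addition (C1–C10 bond) of the chiral imine of dihydrocarvone to ethyl vinyl ketone.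
5. Ring order: ring B is the carvone ring; ring A is annulated onto it (Michael addition, then aldol closure).

Assumption: eudesmane numbering is used (C10 carries the angular methyl, C4 the second methyl, C7 the C11(=C13)–C12 side chain), β means the face of the C10 methyl, and the target is read as (3S,4R,7R,10S) with 3β-O-angeloyl, 4β-OH, 4α-Me and 7β side chain.

**Route**

Step 1
Reactants: 1 (R)-(−)-carvone
Product: 3 (+)-dihydrocarvone (2RS,5R), via lithium enolate 2 (not isolated)
Conditions: LiBH(s-Bu)3 (1.05 equiv), THF, −78 °C; then H2O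
Reagents that add atoms: none
Why: Conjugate (1,4) hydride reduction of the enone leaves the isopropenyl group and C5 untouched, and the C2 epimer mixture is irrelevant because C2 is re-formed in step 3.

Step 2
Reactants: 3 (+)-dihydrocarvone (2RS,5R); 4 (R)-(+)-1-phenylethylamine
Product: 5 (1R)-N-[(5R)-2-methyl-5-(prop-1-en-2-yl)cyclohexylidene]-1-phenylethanamine
Conditions: cat. TsOH, toluene, reflux, Dean–Stark; used crude
Reagents that add atoms: none
Why: Azeotropic imine condensation installs the chiral auxiliary on the ketone without touching C5.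

Step 3
Reactants: 5 imine; 6 ethyl vinyl ketone (pent-1-en-3-one)
Product: 9 (2S,5R)-2-methyl-2-(3-oxopentyl)-5-(prop-1-en-2-yl)cyclohexan-1-one, via secondary enamine tautomer 7 (not isolated), via Michael adduct imine 8 (not isolated)
Conditions: 6 (1.3 equiv, freshly distilled), THF, rt to 40 °C, 3–5 d; then 10% aq AcOH, rt
Reagents that add atoms: water O
Why: Auxiliary-controlled intermolecular Michael addition (deracemizing alkylation through the more substituted secondary enamine in a compact aza-ene-like transition state, acceptor anti to the phenyl group) forms the C1–C10 bond and sets the quaternary C10 as S, cis to the isopropenyl group.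

Step 4
Reactants: 9 diketone
Product: 11 (+)-α-cyperone [(7R,10S)-eudesma-4,11-dien-3-one], via aldol ketol 10 (not isolated)
Conditions: NaOMe, MeOH, rt to 50 °C
Reagents that add atoms: none
Why: Intramolecular aldol condensation (second half of the Robinson annulation) closes ring A as the conjugated enone without affecting C7 or C10.

Step 5
Reactants: 11 (+)-α-cyperone
Product: 12 (7R,10S)-12-hydroxyeudesma-4,11(13)-dien-3-one
Conditions: SeO2 (0.3 equiv), t-BuOOH (3 equiv), CH2Cl2, rt
Reagents that add atoms: selenium dioxide O=[Se]=O (oxygen carrier); tert-butyl hydroperoxide CC(C)(C)OO (terminal oxygen source)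
Why: Selenium dioxide allylic oxidation (ene reaction then [2,3]-shift) attacks the electron-rich 1,1-disubstituted isopropenyl olefin at its methyl group and spares the electron-poor enone; any over-oxidized enal 13 is carried into step 6.

Step 6
Reactants: 12 allylic alcohol
Product: 13 (7R,10S)-3-oxoeudesma-4,11(13)-dien-12-al
Conditions: activated MnO2 (15 equiv), CH2Cl2, rt
Reagents that add atoms: none
Why: MnO2 oxidizes the primary allylic alcohol selectively to the 2-substituted acrolein.

Step 7
Reactants: 13 enal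
Product: 14 (7R,10S)-3-oxoeudesma-4,11(13)-dien-12-oic acid
Conditions: NaClO2, NaH2PO4, 2-methylbut-2-ene, t-BuOH/H2O, 0 °C to rt
Reagents that add atoms: sodium chlorite [Na+].[O-]Cl=O
Why: Pinnick oxidation converts the enal to the acrylic acid without touching the enone, the alkene scavenger removing HOCl.

Step 8
Reactants: 14 acid
Product: 16 methyl (7R,10S)-3-oxoeudesma-4,11(13)-dien-12-oate, via potassium carboxylate 15 (not isolated)
Conditions: K2CO3 (1.5 equiv), MeI (2 equiv), DMF, rt
Reagents that add atoms: iodomethane CI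
Why: SN2 O-alkylation of the carboxylate gives the methyl ester under conditions too mild to enolize the enone.

Step 9
Reactants: 16 enone ester
Product: 17 methyl (3S,7R,10S)-3β-hydroxyeudesma-4,11(13)-dien-12-oate
Conditions: NaBH4 (1 equiv), CeCl3·7H2O (1.1 equiv), MeOH, −40 to 0 °C
Reagents that add atoms: none
Why: Luche 1,2-reduction spares the acrylate, and axial hydride delivery from the α face (anti to the C10 methyl) gives the equatorial 3β-alcohol.

Step 10
Reactants: 17 allylic alcohol
Product: 18 methyl (3S,4S,5R,7R,10S)-4β,5β-epoxy-3β-hydroxyeudesm-11(13)-en-12-oate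
Conditions: VO(acac)2 (5 mol %), t-BuOOH (1.5 equiv, in decane), CH2Cl2, 0 °C to rt
Reagents that add atoms: tert-butyl hydroperoxide CC(C)(C)OO
Why: Hydroxyl-directed vanadium-catalysed epoxidation delivers oxygen to the tetrasubstituted olefin from the face of the 3β-OH, fixing the 4β-oxygen and 4α-methyl, while the electron-poor acrylate is inert.

Step 11
Reactants: 18 epoxy alcohol
Product: 19 methyl (3S,4R,7R,10S)-3β,4β-dihydroxyeudesma-5,11(13)-dien-12-oate
Conditions: Ti(OiPr)4 (1.5 equiv), CH2Cl2, rt; aq potassium sodium tartrate work-up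
Reagents that add atoms: none
Why: In this titanium-mediated epoxy alcohol rearrangement, chelation by the cis epoxy alcohol activates the epoxide so that the tertiary C5–O bond remote from the carbinol breaks and H-6 is lost, and the retained C4–O bond gives the 4β-OH with the Δ5 olefin.

Step 12
Reactants: 19 diol; 20 angelic acid [(Z)-2-methylbut-2-enoic acid]; 21 2,4,6-trichlorobenzoyl chloride
Product: 23 methyl (3S,4R,7R,10S)-3β-angeloyloxy-4β-hydroxyeudesma-5,11(13)-dien-12-oate (target), via mixed anhydride 22 (not isolated)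
Conditions: 20 (3 equiv), 21 (3 equiv), Et3N (6 equiv), toluene, rt, 2 h; then 19, 75 °C, 24–48 h (no DMAP)
Reagents that add atoms: none
Why: Yamaguchi-type mixed-anhydride esterification acylates only the equatorial secondary 3β-OH (the tertiary 4-OH is inert) and, run without nucleophilic catalyst, keeps the Z (angelate) geometry.

**Compound list**
1 | (R)-(−)-carvone, (5R)-2-methyl-5-(prop-1-en-2-yl)cyclohex-2-en-1-one | CC1=CC[C@H](CC1=O)C(C)=C | starting material
2 | lithium (5R)-2-methyl-5-(prop-1-en-2-yl)cyclohex-1-en-1-olate (lithium enolate, not isolated) | [Li+].[O-]C1=C(C)CC[C@H](C1)C(C)=C | intermediate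
3 | (+)-dihydrocarvone, (5R)-2-methyl-5-(prop-1-en-2-yl)cyclohexan-1-one, C2 epimer mixture | CC1CC[C@H](CC1=O)C(C)=C | intermediate
4 | (R)-(+)-1-phenylethylamine | C[C@@H](N)c1ccccc1 | starting material
5 | (1R)-N-[(5R)-2-methyl-5-(prop-1-en-2-yl)cyclohexylidene]-1-phenylethanamine, C2 epimer mixture | CC1CC[C@H](CC1=N[C@H](C)c2ccccc2)C(C)=C | intermediate
6 | ethyl vinyl ketone, pent-1-en-3-one | CCC(=O)C=C | starting material
7 | (5R)-2-methyl-N-[(1R)-1-phenylethyl]-5-(prop-1-en-2-yl)cyclohex-1-en-1-amine (secondary enamine tautomer, not isolated) | C=C(C)[C@H]1CC(N[C@H](C)c2ccccc2)=C(C)CC1 | intermediate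
8 | N-[(1R)-1-phenylethyl]imine of (2S,5R)-2-methyl-2-(3-oxopentyl)-5-(prop-1-en-2-yl)cyclohexan-1-one (Michael adduct imine, not isolated) | C=C(C)[C@H]1CC(=N[C@H](C)c2ccccc2)[C@](C)(CCC(=O)CC)CC1 | intermediate
9 | (2S,5R)-2-methyl-2-(3-oxopentyl)-5-(prop-1-en-2-yl)cyclohexan-1-one | C=C(C)[C@H]1CC(=O)[C@](C)(CCC(=O)CC)CC1 | intermediate
10 | (7R,10S)-5-hydroxyeudesm-11-en-3-one (aldol ketol, mixture at C4 and C5, not isolated) | C=C(C)[C@H]1CC2(O)C(C)C(=O)CC[C@]2(C)CC1 | intermediate
11 | (+)-α-cyperone, (7R,10S)-eudesma-4,11-dien-3-one | C=C(C)[C@H]1CC2=C(C)C(=O)CC[C@]2(C)CC1 | intermediate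
12 | (7R,10S)-12-hydroxyeudesma-4,11(13)-dien-3-one | C=C(CO)[C@H]1CC2=C(C)C(=O)CC[C@]2(C)CC1 | intermediate
13 | (7R,10S)-3-oxoeudesma-4,11(13)-dien-12-al | C=C(C=O)[C@H]1CC2=C(C)C(=O)CC[C@]2(C)CC1 | intermediate
14 | (7R,10S)-3-oxoeudesma-4,11(13)-dien-12-oic acid | C=C(C(=O)O)[C@H]1CC2=C(C)C(=O)CC[C@]2(C)CC1 | intermediate
15 | potassium (7R,10S)-3-oxoeudesma-4,11(13)-dien-12-oate (not isolated) | [K+].[O-]C(=O)C(=C)[C@H]1CC2=C(C)C(=O)CC[C@]2(C)CC1 | intermediate
16 | methyl (7R,10S)-3-oxoeudesma-4,11(13)-dien-12-oate | C=C(C(=O)OC)[C@H]1CC2=C(C)C(=O)CC[C@]2(C)CC1 | intermediate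
17 | methyl (3S,7R,10S)-3β-hydroxyeudesma-4,11(13)-dien-12-oate | C=C(C(=O)OC)[C@H]1CC2=C(C)[C@@H](O)CC[C@]2(C)CC1 | intermediate
18 | methyl (3S,4S,5R,7R,10S)-4β,5β-epoxy-3β-hydroxyeudesm-11(13)-en-12-oate | C=C(C(=O)OC)[C@H]1C[C@]23O[C@@]2(C)[C@@H](O)CC[C@]3(C)CC1 | intermediate
19 | methyl (3S,4R,7R,10S)-3β,4β-dihydroxyeudesma-5,11(13)-dien-12-oate | C=C(C(=O)OC)[C@H]1C=C2[C@](C)(CC[C@H](O)[C@]2(C)O)CC1 | intermediate
20 | angelic acid, (Z)-2-methylbut-2-enoic acid | C/C=C(/C)C(=O)O | starting material
21 | 2,4,6-trichlorobenzoyl chloride | O=C(Cl)c1c(Cl)cc(Cl)cc1Cl | starting material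
22 | angelic 2,4,6-trichlorobenzoic anhydride (mixed anhydride, not isolated) | C/C=C(/C)C(=O)OC(=O)c1c(Cl)cc(Cl)cc1Cl | intermediate
23 | methyl (3S,4R,7R,10S)-3β-angeloyloxy-4β-hydroxyeudesma-5,11(13)-dien-12-oate | C=C(C(=O)OC)[C@H]1C=C2[C@](C)(CC[C@H](OC(=O)/C(C)=C\C)[C@]2(C)O)CC1 | target

**Step count and risks**

Total step count: 12. Longest linear sequence: 12 steps (1 to 23); compounds 4, 6, 20 and 21 enter directly as bought.

The three steps most likely to fail:

Step 11 (epoxy alcohol rearrangement). The tetrasubstituted epoxide could instead open at C4, undergo a 1,2-shift (C4 methyl or a ring bond) to a ketone, or the methyl ester could partly exchange to the isopropyl ester. The fallback sets out from 18 and replaces the chelation-driven isomerization by a protect, ionize and deprotect sequence. Silylation (TBSCl, imidazole, DMF) gives the silyl ether methyl 3β-(tert-butyldimethylsilyloxy)-4β,5β-epoxyeudesm-11(13)-en-12-oate F3. Opening with TMSOTf and 2,6-lutidine (toluene, −78 to 0 °C; ionization at the tertiary C5, which the 3-silyloxy group does not deactivate, then loss of H-6) gives the bis-silyl ether methyl 3β-(tert-butyldimethylsilyloxy)-4β-(trimethylsilyloxy)eudesma-5,11(13)-dien-12-oate F4. Desilylation with HF·pyridine (THF/pyridine) comes back to the route at 19.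

Step 5 (allylic oxidation). Yields are typically moderate, and hydroxylation at the tertiary allylic C7–H or over-oxidation can compete. The fallback sets out from 11 and functionalizes the isopropenyl group by ene-type chlorination instead of C–H oxygenation. Ca(OCl)2 with solid CO2 in CH2Cl2/H2O at 0 °C gives the allylic chloride (7R,10S)-12-chloroeudesma-4,11(13)-dien-3-one F1. Displacement with KOAc in DMF at 60 °C gives the allylic acetate (7R,10S)-3-oxoeudesma-4,11(13)-dien-12-yl acetate F2. Methanolysis (K2CO3, MeOH) comes back to the route at 12.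

Step 12 (angeloylation). The 3-OH sits next to a fully substituted carbinol, so acylation may be slow, and prolonged heating can isomerize the angelate to the tiglate. The fallback sets out from 19 and builds the Z-olefin on the ester instead of transferring a preformed angeloyl group. Acylation of the 3-OH with 2-[bis(2,2,2-trifluoroethoxy)phosphoryl]propanoic acid (EDC·HCl, DMAP, CH2Cl2) gives the phosphonopropionate ester methyl 3β-{2-[bis(2,2,2-trifluoroethoxy)phosphoryl]propanoyloxy}-4β-hydroxyeudesma-5,11(13)-dien-12-oate F5. Z-selective Horner–Wadsworth–Emmons olefination (Still–Gennari; KN(SiMe3)2, 18-crown-6, THF, −78 °C, acetaldehyde) comes back to the route at 23.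

**Further compounds**
F1 | step 5 | (7R,10S)-12-chloroeudesma-4,11(13)-dien-3-one | C=C(CCl)[C@H]1CC2=C(C)C(=O)CC[C@]2(C)CC1
F2 | step 5 | (7R,10S)-3-oxoeudesma-4,11(13)-dien-12-yl acetate | C=C(COC(C)=O)[C@H]1CC2=C(C)C(=O)CC[C@]2(C)CC1
F3 | step 11 | methyl 3β-(tert-butyldimethylsilyloxy)-4β,5β-epoxyeudesm-11(13)-en-12-oate | C=C(C(=O)OC)[C@H]1C[C@]23O[C@@]2(C)[C@@H](O[Si](C)(C)C(C)(C)C)CC[C@]3(C)CC1
F4 | step 11 | methyl 3β-(tert-butyldimethylsilyloxy)-4β-(trimethylsilyloxy)eudesma-5,11(13)-dien-12-oate | C=C(C(=O)OC)[C@H]1C=C2[C@](C)(CC[C@H](O[Si](C)(C)C(C)(C)C)[C@]2(C)O[Si](C)(C)C)CC1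
F5 | step 12 | methyl 3β-{2-[bis(2,2,2-trifluoroethoxy)phosphoryl]propanoyloxy}-4β-hydroxyeudesma-5,11(13)-dien-12-oate | C=C(C(=O)OC)[C@H]1C=C2[C@](C)(CC[C@H](OC(=O)C(C)P(=O)(OCC(F)(F)F)OCC(F)(F)F)[C@]2(C)O)CC1
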